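**Retrosynthetic overview**

- Kuwanon E is traced back to an acyclic, enantiopure δ-hydroxy diketo-dioxinone. Rings C and A are both made from it in the last operation.
- Ring C closes first: cyclodehydration of the hydroxyl onto the C8a ketone, with the C2–O bond untouched. Ring A follows in the same flask: dioxinone thermolysis gives an acylketene that closes the C4a–C5 bond.
- The cascade precursor comes from a Claisen C-acylation of a keto-dioxinone dianion (the C4a–C5 triketide unit) with an (S)-β-hydroxy ester (C2–C4).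
- The (S)-β-hydroxy ester comes from a catalytic asymmetric acetate aldol on the ring B aldehyde. This sets the only stereocentre.
- Ring B is bought as resorcinol, then geranylated and formylated. The keto-dioxinone comes from the diketene–acetone adduct and acetyl chloride.

**Abbreviations and assumptions**

Geranyl = (2E)-3,7-dimethylocta-2,6-dien-1-yl. TBS = tert-butyldimethylsilyl. Ar = 2,4-bis(TBS-oxy)-5-geranylphenyl. Atom labels (C2, C4a, C5, C8a) follow flavanone numbering.

Assumption 1: in step 4 the (S,S) bisphosphoramide is taken to direct addition to the Si face of the aldehyde (the (R,R) catalyst being taken as Re-selective with aromatic aldehydes); if the aldol product proves to be R, the (R,R) catalyst is used with nothing else changed.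

Assumption 2: compound 13 is drawn as the open-chain triketo tautomer; it is handled as the enol mixture in which δ-hydroxy-1,3-diketones are normally isolated.

**Route**

Step 1
Reactants: 1 resorcinol (benzene-1,3-diol); 2 geraniol ((2E)-3,7-dimethylocta-2,6-dien-1-ol)
Product: 3 4-geranylresorcinol (4-geranylbenzene-1,3-diol)
Conditions: 1 (3 equiv), acidic Al2O3, ClCH2CH2Cl, 80 °C
Reagents that add atoms: none
Why: Friedel–Crafts-type allylation on the acidic Al2O3 surface, in which a tight geranyl ion pair attacks the most nucleophilic unhindered carbon of resorcinol (C4, ortho to one OH and para to the other), so the E alkene is kept and excess resorcinol suppresses dialkylation.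

Step 2
Reactants: 3 4-geranylresorcinol
Product: 5 5-geranyl-2,4-dihydroxybenzaldehyde, via iminium salt 4 (not isolated)
Conditions: POCl3 (1.2 equiv), DMF (1.5 equiv), MeCN, −15 °C to rt; then aq NaOAc, rt
Reagents that add atoms: N,N-dimethylformamide `CN(C)C=O` (formyl carbon); water `O` (carbonyl oxygen)
Why: Vilsmeier–Haack formylation goes to the one open position that is ortho to one OH and para to the other (as in the standard synthesis of 2,4-dihydroxybenzaldehydes), the chloroiminium ion being too weak an electrophile to touch the trisubstituted alkenes and the buffered hydrolysis sparing the acid-sensitive ortho-geranylphenol.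

Step 3
Reactants: 5 5-geranyl-2,4-dihydroxybenzaldehyde
Product: 6 2,4-bis(TBS-oxy)-5-geranylbenzaldehyde
Conditions: t-BuMe2SiCl (2.5 equiv), imidazole (5 equiv), DMF, rt
Reagents that add atoms: tert-butyldimethylsilyl chloride `CC(C)(C)[Si](C)(C)Cl`
Why: Standard imidazole-promoted O-silylation of both phenols makes the aldehyde compatible with the Lewis-acid aldol and the later lithium amide chemistry and allows a mild fluoride release at the end.

Step 4
Reactants: 6 2,4-bis(TBS-oxy)-5-geranylbenzaldehyde; 7 tert-butyl[(1-methoxyethenyl)oxy]dimethylsilane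
Product: 9 methyl (3S)-3-Ar-3-hydroxypropanoate, via trichlorosilyl ether 8 (not isolated)
Conditions: 7 (1.2 equiv), SiCl4 (1.1 equiv), (S,S)-N,N'-bis[4,5-dihydro-3,5-dimethyl-4-(3H-dinaphtho[2,1-d:1',2'-f][1,3,2]diazaphosphepin-4-oxide)]-N,N'-dimethyl-1,5-pentanediamine (5 mol%), i-Pr2NEt (10 mol%), CH2Cl2, −78 °C; then sat. aq NaHCO3
Reagents that add atoms: none
Why: Denmark-type Lewis-base-activated SiCl4 Mukaiyama acetate aldol, in which the chiral bisphosphoramide-bound trichlorosilyl cation binds the aldehyde and lets the silyl ketene acetal add to its Si face, setting the only stereocentre as S (the future C2), while i-Pr2NEt scavenges HCl so that the silyl ethers and alkenes survive.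

Step 5
Reactants: 10 2,2,6-trimethyl-4H-1,3-dioxin-4-one; 11 acetyl chloride
Product: 12 2,2-dimethyl-6-(2-oxopropyl)-4H-1,3-dioxin-4-one
Conditions: 10 (2.0 equiv), LiN(SiMe3)2 (2.0 equiv), THF, −78 °C; 11 (1.0 equiv), −78 to −20 °C; aq NH4Cl
Reagents that add atoms: none
Why: Claisen-type γ-C-acylation of the lithium dienolate of the dioxinone (a vinylogous ester enolate) with acetyl chloride, the second equivalent of dienolate deprotonating the more acidic product so that it is not acylated again.

Step 6
Reactants: 9 methyl (3S)-3-Ar-3-hydroxypropanoate; 12 2,2-dimethyl-6-(2-oxopropyl)-4H-1,3-dioxin-4-one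
Product: 13 6-[(6S)-6-Ar-6-hydroxy-2,4-dioxohexyl]-2,2-dimethyl-4H-1,3-dioxin-4-one
Conditions: 12 (3.5 equiv), LiN(i-Pr)2 (7.0 equiv), THF, −78 °C, 1 h; then 9, −78 to −40 °C; AcOH, −78 °C
Reagents that add atoms: none
Why: Crossed Claisen condensation of the 1,3-dianion of 12, which reacts at its terminal, last-formed carbanion with the methyl ester of 9 while the hydroxyl of 9 is masked in the flask as its lithium alkoxide (unable to β-eliminate), the same way δ-hydroxy-β-keto esters are made from unprotected β-hydroxy esters, and the stereocentre is not touched.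

Step 7
Reactants: 13 6-[(6S)-6-Ar-6-hydroxy-2,4-dioxohexyl]-2,2-dimethyl-4H-1,3-dioxin-4-one
Product: 17 Kuwanon E ((2S)-2-(5-geranyl-2,4-dihydroxyphenyl)-5,7-dihydroxy-2,3-dihydro-4H-chromen-4-one), via dihydropyranone 14 (not isolated), via acylketene 15 (not isolated), via bis-silyl flavanone 16 (not isolated)
Conditions: pyridinium p-toluenesulfonate (5 mol%), 4 Å MS, PhMe (0.005 M), 45 °C, 2 h; then 110 °C, 1 h; then 0 °C, THF, Bu4NF/AcOH (1:1, 4 equiv), 1 h
Reagents that add atoms: none
Why: Proposed new method: the weak acid converts the δ-hydroxy-1,3-diketone into its six-membered hemiketal at C8a and dehydrates it (the usual cyclodehydration of δ-hydroxy-1,3-diketones) to dihydropyranone 14 without breaking the C2–O or C2–H bond, so the S centre is carried over with retention and the sieves remove the water; heating then expels acetone by retro-[4+2] to give acylketene 15, whose enol is a dienylketene (C4a=C8a–C8=C7–C6=C5=O) that closes the C4a–C5 bond by 6π-electrocyclization (equivalently, C-acylation of the nucleophilic vinylogous-ester carbon C4a) and tautomerizes to the 5,7-dihydroxy aromatic ring of 16, the closest known reactions being the thermal dioxinone-to-acylketene cyclization–aromatization cascades used for resorcylates and the dienylketene electrocyclization of the Danheiser benzannulation, and buffered fluoride finally cleaves the two aryl silyl ethers without the basic conditions that open flavanones.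

**Compound list**

1 | resorcinol (benzene-1,3-diol) | `Oc1cccc(O)c1` | starting material
2 | geraniol ((2E)-3,7-dimethylocta-2,6-dien-1-ol) | `CC(C)=CCC/C(C)=C/CO` | starting material
3 | 4-geranylresorcinol (4-geranylbenzene-1,3-diol) | `CC(C)=CCC/C(C)=C/Cc1ccc(O)cc1O` | intermediate
4 | (5-geranyl-2,4-dihydroxyphenyl)methylidene-dimethyliminium chloride | `CC(C)=CCC/C(C)=C/Cc1cc(C=[N+](C)C)c(O)cc1O.[Cl-]` | intermediate
5 | 5-geranyl-2,4-dihydroxybenzaldehyde | `CC(C)=CCC/C(C)=C/Cc1cc(C=O)c(O)cc1O` | intermediate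
6 | 2,4-bis(TBS-oxy)-5-geranylbenzaldehyde | `CC(C)=CCC/C(C)=C/Cc1cc(C=O)c(O[Si](C)(C)C(C)(C)C)cc1O[Si](C)(C)C(C)(C)C` | intermediate
7 | tert-butyl[(1-methoxyethenyl)oxy]dimethylsilane | `C=C(OC)O[Si](C)(C)C(C)(C)C` | starting material
8 | methyl (3S)-3-Ar-3-(trichlorosilyloxy)propanoate | `COC(=O)C[C@H](O[Si](Cl)(Cl)Cl)c1cc(C/C=C(\C)CCC=C(C)C)c(O[Si](C)(C)C(C)(C)C)cc1O[Si](C)(C)C(C)(C)C` | intermediate
9 | methyl (3S)-3-Ar-3-hydroxypropanoate | `COC(=O)C[C@H](O)c1cc(C/C=C(\C)CCC=C(C)C)c(O[Si](C)(C)C(C)(C)C)cc1O[Si](C)(C)C(C)(C)C` | intermediate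
10 | 2,2,6-trimethyl-4H-1,3-dioxin-4-one | `CC1=CC(=O)OC(C)(C)O1` | starting material
11 | acetyl chloride | `CC(Cl)=O` | starting material
12 | 2,2-dimethyl-6-(2-oxopropyl)-4H-1,3-dioxin-4-one | `CC(=O)CC1=CC(=O)OC(C)(C)O1` | intermediate
13 | 6-[(6S)-6-Ar-6-hydroxy-2,4-dioxohexyl]-2,2-dimethyl-4H-1,3-dioxin-4-one | `CC1(C)OC(=O)C=C(CC(=O)CC(=O)C[C@H](O)c2cc(C/C=C(\C)CCC=C(C)C)c(O[Si](C)(C)C(C)(C)C)cc2O[Si](C)(C)C(C)(C)C)O1` | intermediate
14 | (2S)-2-Ar-6-[(2,2-dimethyl-4-oxo-4H-1,3-dioxin-6-yl)methyl]-2,3-dihydro-4H-pyran-4-one | `O=C1C[C@@H](c2cc(C/C=C(\C)CCC=C(C)C)c(O[Si](C)(C)C(C)(C)C)cc2O[Si](C)(C)C(C)(C)C)OC(CC2=CC(=O)OC(C)(C)O2)=C1` | intermediate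
15 | (2S)-2-Ar-6-(2,4-dioxobut-3-en-1-yl)-2,3-dihydro-4H-pyran-4-one (acylketene) | `O=C=CC(=O)CC1=CC(=O)C[C@@H](c2cc(C/C=C(\C)CCC=C(C)C)c(O[Si](C)(C)C(C)(C)C)cc2O[Si](C)(C)C(C)(C)C)O1` | intermediate
16 | (2S)-2-Ar-5,7-dihydroxy-2,3-dihydro-4H-chromen-4-one (2',4'-bis-O-TBS Kuwanon E) | `O=C1C[C@@H](c2cc(C/C=C(\C)CCC=C(C)C)c(O[Si](C)(C)C(C)(C)C)cc2O[Si](C)(C)C(C)(C)C)Oc2cc(O)cc(O)c12` | intermediate
17 | Kuwanon E ((2S)-2-(5-geranyl-2,4-dihydroxyphenyl)-5,7-dihydroxy-2,3-dihydro-4H-chromen-4-one) | `CC(C)=CCC/C(C)=C/Cc1cc([C@@H]2CC(=O)c3c(O)cc(O)cc3O2)c(O)cc1O` | target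

**Step count and risks**

Total: 7 steps. Longest linear sequence: 6 steps (1, 2, 3, 4, 6, 7 from resorcinol and geraniol); step 5 is a one-step side branch.

The three steps most likely to fail, most likely first:

Step 7. The acylketene may oligomerize or be trapped if attack by C4a is slow, and acid plus heat could erode the ee. The fallback sets out from 13. It is cyclodehydrated on its own (pyridinium p-toluenesulfonate, 4 Å MS, CH2Cl2, rt) and 14 is isolated. Heating 14 with thiophenol (PhMe, 100 °C) traps the ketene as the S-phenyl β-keto thioester F1. Ring A is then closed ionically instead of pericyclically, by a magnesium-mediated soft-enolization Dieckmann condensation (MgBr2·OEt2, i-Pr2NEt, CH2Cl2, rt) in which the dienolate α-carbon (C4a) is acylated. This comes back to the route at 16, which is desilylated as in the last stage of step 7.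

Step 6. The unprotected lithium aldolate of 9 may undergo retro-aldol, or the ester may only be enolized. The fallback sets out from 9. The hydroxyl is silylated (Et3SiOTf, 2,6-lutidine) to the triethylsilyl ether F2. The ester is converted (MeNH(OMe)·HCl, i-PrMgCl, THF, −20 °C) into the Weinreb amide F3. F3 acylates the dianion of 12 (LiN(i-Pr)2, THF, −78 °C) to give the O-triethylsilyl diketo-dioxinone F4. Selective removal of the alkyl silyl ether (HF·pyridine, pyridine, THF, 0 °C) comes back to the route at 13.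

Step 4. The hindered, electron-rich ortho-silyloxy aldehyde may react slowly, with low ee or with the opposite sense. The fallback sets out from 6 and sets the stereocentre by reduction instead of C–C bond formation. Roskamp homologation with methyl diazoacetate (NbCl5 5 mol%, CH2Cl2, rt) gives the β-keto ester F5. Noyori asymmetric transfer hydrogenation (RuCl[(S,S)-TsDPEN](p-cymene) 1 mol%, HCO2H/Et3N 5:2, rt) gives the S benzylic alcohol, as with aryl ketones. This comes back to the route at 9.

**Further compounds**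

F1 | step 7 | S-phenyl 4-[(2S)-2-Ar-4-oxo-3,4-dihydro-2H-pyran-6-yl]-3-oxobutanethioate | `O=C(CC(=O)CC1=CC(=O)C[C@@H](c2cc(C/C=C(\C)CCC=C(C)C)c(O[Si](C)(C)C(C)(C)C)cc2O[Si](C)(C)C(C)(C)C)O1)Sc1ccccc1`
F2 | step 6 | methyl (3S)-3-Ar-3-(triethylsilyloxy)propanoate | `COC(=O)C[C@H](O[Si](CC)(CC)CC)c1cc(C/C=C(\C)CCC=C(C)C)c(O[Si](C)(C)C(C)(C)C)cc1O[Si](C)(C)C(C)(C)C`
F3 | step 6 | (3S)-3-Ar-N-methoxy-N-methyl-3-(triethylsilyloxy)propanamide | `CON(C)C(=O)C[C@H](O[Si](CC)(CC)CC)c1cc(C/C=C(\C)CCC=C(C)C)c(O[Si](C)(C)C(C)(C)C)cc1O[Si](C)(C)C(C)(C)C`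
F4 | step 6 | 6-[(6S)-6-Ar-2,4-dioxo-6-(triethylsilyloxy)hexyl]-2,2-dimethyl-4H-1,3-dioxin-4-one | `CC1(C)OC(=O)C=C(CC(=O)CC(=O)C[C@H](O[Si](CC)(CC)CC)c2cc(C/C=C(\C)CCC=C(C)C)c(O[Si](C)(C)C(C)(C)C)cc2O[Si](C)(C)C(C)(C)C)O1`
F5 | step 4 | methyl 3-Ar-3-oxopropanoate | `COC(=O)CC(=O)c1cc(C/C=C(\C)CCC=C(C)C)c(O[Si](C)(C)C(C)(C)C)cc1O[Si](C)(C)C(C)(C)C`
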